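The target is a reduced aldol: benzylic C1 of the saturated ring B lies between the ring carbinol C2 and the side-chain carbinol C1'. The route therefore joins C1 to C1' by adding the enol silane of 6,7-dimethoxy-2-tetralone, which enolizes toward the benzylic C1, to silyl-protected (E)-4-hydroxycinnamaldehyde under a chiral (acyloxy)borane catalyst. This one operation unites both fragments and sets C1 and C1' through an open transition state, giving the syn adduct that the ring-locked E-enolate cannot reach through a closed one. The new C1' hydroxyl then holds the C2 ketone in a temporary boron chelate that steers hydride to the cis, 1,3-syn diol.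

Key step: step 3

Remark on numbering: tetralin atoms are C1–C4, C4a, C5–C8, C8a (ring A = dimethoxy arene, ring B = carbocycle, ring C = phenol ring); the side chain is C1' (carbinol), C2'=C3'.

Assumption: the ligand of step 3, (2R,3R)-2-O-(2,6-diisopropoxybenzoyl)tartaric acid, is a known compound (acylation of dibenzyl (2R,3R)-tartrate with 2,6-diisopropoxybenzoyl chloride, then hydrogenolysis). It is used in catalytic amount and is not counted as a step.

Step 1
Reactants: 1 (2E)-3-(4-hydroxyphenyl)prop-2-enal
Product: 2 (2E)-3-[4-(tert-butyldimethylsilyloxy)phenyl]prop-2-enal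
Conditions: TBSCl, imidazole, DMF, 0 °C to rt
Reagents that add atoms: tert-butyldimethylsilyl chloride, CC(C)(C)[Si](C)(C)Cl
Why: Imidazole-promoted silylation of the phenol (silyl ether protection) should leave the aldehyde and the E-alkene untouched, and no stereocenter is formed.

Step 2
Reactants: 3 6,7-dimethoxy-3,4-dihydronaphthalen-2(1H)-one
Product: 4 [(6,7-dimethoxy-3,4-dihydronaphthalen-2-yl)oxy]trimethylsilane
Conditions: TMSOTf, Et3N, CH2Cl2, 0 °C; non-aqueous work-up (pentane, filtration)
Reagents that add atoms: trimethylsilyl trifluoromethanesulfonate, C[Si](C)(C)OS(=O)(=O)C(F)(F)F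
Why: Soft enolization with silyl triflate and amine (silyl enol ether formation) should give only the arene-conjugated C1=C2 enol silane, because the C1 hydrogens are benzylic and α to the carbonyl and so far more acidic than those at C3.

Step 3
Reactants: 4 [(6,7-dimethoxy-3,4-dihydronaphthalen-2-yl)oxy]trimethylsilane; 2 (2E)-3-[4-(tert-butyldimethylsilyloxy)phenyl]prop-2-enal
Product: 6 (1R)-1-[(1S,2E)-3-[4-(tert-butyldimethylsilyloxy)phenyl]-1-hydroxyprop-2-en-1-yl]-6,7-dimethoxy-3,4-dihydronaphthalen-2(1H)-one, via aldol trimethylsilyl ether 5 (not isolated)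
Conditions: (2R,3R)-2-O-(2,6-diisopropoxybenzoyl)tartaric acid (20 mol %), BH3·THF (20 mol %), EtCN, 0 °C; 2 then 4, −78 °C; then citric acid, MeOH, 0 °C
Reagents that add atoms: none
Why: Catalytic asymmetric Mukaiyama aldol addition: the chiral (acyloxy)borane binds the aldehyde oxygen anti to the styryl group, the electron-rich C1 of enol silane 4 attacks the carbonyl carbon in an open antiperiplanar transition state, and silyl transfer to the aldolate oxygen releases the catalyst and gives 5, which mild acidic methanolysis converts to 6. The closest known reaction type is the (acyloxy)borane-catalysed addition of ketone enol silanes to enals, which is known to give 1,2-adducts and syn aldols from either enol geometry. No ring is closed. C1' is set by the catalyst, whose 2,6-diisopropoxybenzoyl arene is expected to cover the si face of the bound aldehyde so that re-face attack gives the (S) carbinol; C1 is set by the open transition state, in which the styryl group lies next to C1–H and away from the ring A carbon C8a, giving the syn (C8a/OH) adduct. The step needs C1 over C3 regioselectivity, secured by the conjugated position of the enol double bond in 4, and 1,2- over 1,4-addition, secured by Lewis acid activation of the carbonyl carbon at −78 °C.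

Step 4
Reactants: 6 (1R)-1-[(1S,2E)-3-[4-(tert-butyldimethylsilyloxy)phenyl]-1-hydroxyprop-2-en-1-yl]-6,7-dimethoxy-3,4-dihydronaphthalen-2(1H)-one
Product: 8 (1S,2R)-1-[(1S,2E)-3-[4-(tert-butyldimethylsilyloxy)phenyl]-1-hydroxyprop-2-en-1-yl]-6,7-dimethoxy-1,2,3,4-tetrahydronaphthalen-2-ol, via diethylboron chelate 7 (not isolated)
Conditions: Et2BOMe, THF/MeOH (4:1), −78 °C; NaBH4, −78 °C; then pH 7 buffer, MeOH co-evaporation
Reagents that add atoms: none
Why: Narasaka–Prasad reduction: the C1' hydroxyl and the C2 carbonyl are tied into the six-membered boron chelate 7 with the styryl group equatorial and C8a axial, and external hydride should add to C2 axially, anti to C8a and to the side chain, which sets C2 (R) as the 1,3-syn carbinol cis to the C1 substituent.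

Step 5
Reactants: 8 (1S,2R)-1-[(1S,2E)-3-[4-(tert-butyldimethylsilyloxy)phenyl]-1-hydroxyprop-2-en-1-yl]-6,7-dimethoxy-1,2,3,4-tetrahydronaphthalen-2-ol
Product: 9 (1S,2R)-1-[(1S,2E)-1-hydroxy-3-(4-hydroxyphenyl)prop-2-en-1-yl]-6,7-dimethoxy-1,2,3,4-tetrahydronaphthalen-2-ol
Conditions: TBAF, AcOH, THF, 0 °C
Reagents that add atoms: none
Why: Fluoride should cleave the aryl silyl ether selectively (silyl ether deprotection), acetic acid buffering the phenoxide so that the allylic diol is not exposed to free base, and no stereocenter is touched.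

Compound list
1 | (2E)-3-(4-hydroxyphenyl)prop-2-enal (4-hydroxycinnamaldehyde) | O=C/C=C/c1ccc(O)cc1 | starting material
2 | (2E)-3-[4-(tert-butyldimethylsilyloxy)phenyl]prop-2-enal | O=C/C=C/c1ccc(O[Si](C)(C)C(C)(C)C)cc1 | intermediate
3 | 6,7-dimethoxy-3,4-dihydronaphthalen-2(1H)-one (6,7-dimethoxy-2-tetralone) | COc1cc2c(cc1OC)CC(=O)CC2 | starting material
4 | [(6,7-dimethoxy-3,4-dihydronaphthalen-2-yl)oxy]trimethylsilane (C1=C2 enol silane) | COc1cc2c(cc1OC)C=C(O[Si](C)(C)C)CC2 | intermediate
5 | (1R)-1-[(1S,2E)-3-[4-(tert-butyldimethylsilyloxy)phenyl]-1-(trimethylsilyloxy)prop-2-en-1-yl]-6,7-dimethoxy-3,4-dihydronaphthalen-2(1H)-one (syn aldol, C1' oxygen silylated) | COc1cc2c(cc1OC)[C@H]([C@@H](O[Si](C)(C)C)/C=C/c1ccc(O[Si](C)(C)C(C)(C)C)cc1)C(=O)CC2 | intermediate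
6 | (1R)-1-[(1S,2E)-3-[4-(tert-butyldimethylsilyloxy)phenyl]-1-hydroxyprop-2-en-1-yl]-6,7-dimethoxy-3,4-dihydronaphthalen-2(1H)-one (syn aldol, C8a and C1' hydroxyl syn) | COc1cc2c(cc1OC)[C@H]([C@@H](O)/C=C/c1ccc(O[Si](C)(C)C(C)(C)C)cc1)C(=O)CC2 | intermediate
7 | diethylboron chelate of 6 (boron on the C1' alkoxide oxygen and coordinated by the C2 carbonyl oxygen; C1 and C1' as in 6) | COc1cc2c(cc1OC)[C@H]([C@@H](O3)/C=C/c1ccc(O[Si](C)(C)C(C)(C)C)cc1)C(=[O+][B-]3(CC)CC)CC2 | intermediate
8 | (1S,2R)-1-[(1S,2E)-3-[4-(tert-butyldimethylsilyloxy)phenyl]-1-hydroxyprop-2-en-1-yl]-6,7-dimethoxy-1,2,3,4-tetrahydronaphthalen-2-ol (C2 hydroxyl cis to the C1 side chain, 1,3-syn diol) | COc1cc2c(cc1OC)[C@H]([C@@H](O)/C=C/c1ccc(O[Si](C)(C)C(C)(C)C)cc1)[C@H](O)CC2 | intermediate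
9 | (1S,2R)-1-[(1S,2E)-1-hydroxy-3-(4-hydroxyphenyl)prop-2-en-1-yl]-6,7-dimethoxy-1,2,3,4-tetrahydronaphthalen-2-ol | COc1cc2c(cc1OC)[C@H]([C@@H](O)/C=C/c1ccc(O)cc1)[C@H](O)CC2 | target

Total step count: 5
Longest linear sequence: 4 steps (3 → 4 → 6 → 8 → 9)

Steps most likely to fail

Step 3. The open transition state may discriminate poorly between syn and anti approach for a ring-fused enol silane, or the catalyst may shield the face of this electron-rich enal less well than expected. The fallback sets out from 3 and 2 and comes back at 8; it makes the C1–C1' bond without stereocontrol and sets the three centres afterwards. The lithium enolate of 3 (LDA, THF, −78 °C, deprotonation at the benzylic C1) is added to 2 to give the aldol as a stereoisomer mixture F1. C1 of F1 is configurationally labile, so asymmetric transfer hydrogenation with RuCl(p-cymene)(TsDPEN) in HCO2H/Et3N should reduce it under dynamic kinetic resolution to the cis (1S,2R) alcohol as its two C1' epimers F2. The ligand enantiomer would be chosen in a trial run so that the 2R carbinol results. MnO2 in CH2Cl2 should then oxidize only the allylic C1' carbinol and converge both epimers on the β-hydroxy enone F3. Et2BOMe/NaBH4 in THF/MeOH at −78 °C should reduce the enone carbonyl under direction of the C2 hydroxyl to the 1,3-syn diol, which is 8.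

Step 4. Enolization of 6 before chelation would erode C1, the C1' hydroxyl could be lost by β-elimination to the dienone, or hydride could arrive from the side-chain face. The fallback sets out from 5 and comes back at 8; it replaces chelation control by steric approach control on the silylated aldol. Step 3 is worked up with NaHCO3 instead of citric acid/MeOH so that 5 is isolated. LiBH(s-Bu)3 in THF at −78 °C should then attack C2 anti to the pseudoaxial C1 side chain and give the cis alcohol with the C1' oxygen still silylated F4. Citric acid in MeOH at 0 °C removes the trimethylsilyl group and gives 8.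

Step 5. Once the phenoxide is liberated, the doubly activated allylic carbinol may ionize toward a vinylogous quinone methide, or the product may degrade on contact with fluoride. The fallback sets out from 1 and comes back at 9; it changes the phenol protecting group so that the last step is neutral and fluoride-free. Compound 1 is alkylated (allyl bromide, K2CO3, acetone) to the allyl ether enal F5. The conditions of step 3 applied to F5 and 4 should give, via the aldol trimethylsilyl ether F6, the syn aldol F7. The conditions of step 4 should give, via the boron chelate F8, the allyl-protected diol F9. Pd(PPh3)4 (catalytic) with morpholine in THF at rt then transfers the allyl group to the amine and gives 9.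

Further compounds
F1 | step 3 | 1-[(2E)-3-[4-(tert-butyldimethylsilyloxy)phenyl]-1-hydroxyprop-2-en-1-yl]-6,7-dimethoxy-3,4-dihydronaphthalen-2(1H)-one, stereoisomer mixture at C1 and C1' | COc1cc2c(cc1OC)C(C(O)/C=C/c1ccc(O[Si](C)(C)C(C)(C)C)cc1)C(=O)CC2
F2 | step 3 | (1S,2R)-1-[(2E)-3-[4-(tert-butyldimethylsilyloxy)phenyl]-1-hydroxyprop-2-en-1-yl]-6,7-dimethoxy-1,2,3,4-tetrahydronaphthalen-2-ol, both C1' epimers | COc1cc2c(cc1OC)[C@H](C(O)/C=C/c1ccc(O[Si](C)(C)C(C)(C)C)cc1)[C@H](O)CC2
F3 | step 3 | (2E)-3-[4-(tert-butyldimethylsilyloxy)phenyl]-1-[(1S,2R)-2-hydroxy-6,7-dimethoxy-1,2,3,4-tetrahydronaphthalen-1-yl]prop-2-en-1-one | COc1cc2c(cc1OC)[C@H](C(=O)/C=C/c1ccc(O[Si](C)(C)C(C)(C)C)cc1)[C@H](O)CC2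
F4 | step 4 | (1S,2R)-1-[(1S,2E)-3-[4-(tert-butyldimethylsilyloxy)phenyl]-1-(trimethylsilyloxy)prop-2-en-1-yl]-6,7-dimethoxy-1,2,3,4-tetrahydronaphthalen-2-ol | COc1cc2c(cc1OC)[C@H]([C@@H](O[Si](C)(C)C)/C=C/c1ccc(O[Si](C)(C)C(C)(C)C)cc1)[C@H](O)CC2
F5 | step 5 | (2E)-3-[4-(prop-2-en-1-yloxy)phenyl]prop-2-enal | O=C/C=C/c1ccc(OCC=C)cc1
F6 | step 5 | (1R)-6,7-dimethoxy-1-[(1S,2E)-3-[4-(prop-2-en-1-yloxy)phenyl]-1-(trimethylsilyloxy)prop-2-en-1-yl]-3,4-dihydronaphthalen-2(1H)-one | COc1cc2c(cc1OC)[C@H]([C@@H](O[Si](C)(C)C)/C=C/c1ccc(OCC=C)cc1)C(=O)CC2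
F7 | step 5 | (1R)-1-[(1S,2E)-1-hydroxy-3-[4-(prop-2-en-1-yloxy)phenyl]prop-2-en-1-yl]-6,7-dimethoxy-3,4-dihydronaphthalen-2(1H)-one | COc1cc2c(cc1OC)[C@H]([C@@H](O)/C=C/c1ccc(OCC=C)cc1)C(=O)CC2
F8 | step 5 | diethylboron chelate of F7 (boron on the C1' alkoxide oxygen and coordinated by the C2 carbonyl oxygen) | COc1cc2c(cc1OC)[C@H]([C@@H](O3)/C=C/c1ccc(OCC=C)cc1)C(=[O+][B-]3(CC)CC)CC2
F9 | step 5 | (1S,2R)-1-[(1S,2E)-1-hydroxy-3-[4-(prop-2-en-1-yloxy)phenyl]prop-2-en-1-yl]-6,7-dimethoxy-1,2,3,4-tetrahydronaphthalen-2-ol | COc1cc2c(cc1OC)[C@H]([C@@H](O)/C=C/c1ccc(OCC=C)cc1)[C@H](O)CC2
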